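Minutes of the short meeting on this flask, which repeats the south-west run and has been followed that far.

- south-west: substrate 0.40 M; coupling partner 0.44 M; free catalyst 0.40 mM; added ligand 1 mM; the very flask that is asked about, followed so far
- flask: substrate 0.40 M; coupling partner 0.440 M; free catalyst 0.40 mM; added ligand 1.0 mM

south-west run (percent of the substrate charged)

| time / min | product / % |
|---|---|
| 0.833 | 3.9 |
| 2.50 | 11.6 |
| 4.00 | 18.4 |
| 6.00 | 25.9 |
| 10.0 | 40.0 |
| 12.0 | 46.5 |

(scatter of a reading: 0.3 percentage points)

* factor on the rate of making product when 30 % of the substrate are converted if coupling partner is charged twice over
* factor on the rate when 30 % of the substrate are converted if free catalyst is charged at 4.0 mM instead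

- no earlier run changes the charge of free catalyst; that part of a forecast is a guess
- no earlier run changes the charge of coupling partner; that part of a forecast is a guess

The chair asked that both questions be put in powers of ten, and proposed carrying a single quantity: the decade span d, the base-ten logarithm of the factor on the amount present at the point looked at, with catalyst counted by its charge. Going from 0.40 mM to 4.0 mM of free catalyst gives d = 1.00. At 30 % conversion, 0.120 M of coupling partner has been used, one for one with substrate, so a doubled charge leaves 0.760 M instead of 0.320 M, and d = 0.376. She defined the slope n as decades of rate per decade of charge, the usual reaction order, so that the factor on the rate is ten to the power n·d.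

The first speaker then read the south-west run. Between its early and late stretches, the rate fell by 0.869 decades per decade of substrate lost, a rough reading given the scatter. But substrate and coupling partner fall together there, so he said the run could not divide that slope between them. Were all of the fall the partner's, its n, reckoned on the partner's own concentrations, would read 0.985, and doubling the charge would give 2.34.

For the catalyst, no run offers any slope. The second speaker argued for n of one, hence a factor of 10.0.

The forecast stood apart from that figure, at 6 (range 2.5 to 20), and gave 1.15 (range 0.95 to 1.8) for the partner: “So the partner looks near zero order, probably saturated, and doubling it should change little.”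

    substrate + free catalyst → catalyst intermediate A (k = 14.1 /M/s)
    free catalyst ⇌ dormant form (K = 1.33, k = 0.00382 /s)
    coupling partner + catalyst intermediate B → catalyst intermediate C (k = 8.71 /M/s)
    catalyst intermediate E → free catalyst + product (k = 5.65 /s)
    catalyst intermediate C → catalyst intermediate D (k = 5.61 /s)
    catalyst intermediate D → by-product + catalyst intermediate E (k = 4.43 /s)
    catalyst intermediate A → catalyst intermediate B (k = 9.44 /s)
    free catalyst + added ligand ⇌ idle complex (K = 440 /M, k = 26.5 /M/s)

The flask gives 1.16 for the doubled coupling partner and 11.7 for 4.0 mM of free catalyst. At that catalyst charge and the same conversion, catalyst intermediate D holds 16.1 % of the catalyst. Over its d of 1.00, the catalyst factor spans 1.07 decades, so the mean n for free catalyst across that span is 1.07. Over a d of 0.376, the coupling partner's factor spans 0.0645 decades, so its mean n across that whole span is 0.171.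

Readings and results were computed with constants of no real substance; the scatter is artificial.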